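5 questions stand on this flask: which set-up gives the most product, and how much each of the 4 gives.

    coupling partner + intermediate A → product (k1 = 0.00600 M⁻¹ min⁻¹)
    intermediate A ⇌ intermediate B (K2 = 0.97, k2 = 1.79 × 10⁻⁴ min⁻¹)
    intermediate C ⇌ intermediate D (K3 = 0.27, k3 = 1.77 × 10⁻⁴ min⁻¹)
    intermediate A → intermediate C (k4 = 6.56 × 10⁻⁴ min⁻¹)
    starting material + coupling partner → intermediate A (k5 = 0.00136 M⁻¹ min⁻¹)

| setting | dawn | noon | autumn | midnight |
|---|---|---|---|---|
| starting material | 0.33 M | 0.33 M | 0.33 M (fed, over 12.5 h) | 0.33 M |
| coupling partner | 0.660 M | 0.660 M (fed, over 12.5 h) | 0.660 M | 0.660 M |
| time | 25 h | 25 h | 25 h |  |
| remark | a closed flask charged with all of it at once and left for 25 h | all but coupling partner at the start; coupling partner goes in evenly over 12.5 h, the run ends at 25 h | a stirred flask in which starting material is dosed at a steady rate over 12.5 h without added volume, worked up at 25 h | one stirred flow tank at steady state, fed with the mixture as stated, mean residence time 25 h |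

1. the set-up with the highest amount of product at the outlet or at the end, in percent of the starting material put in ("none" if the first two lie within 2 percentage points) (dawn / noon / autumn / midnight / none)
2. amount of product at the outlet or at the end, in percent of the starting material put in, dawn
3. amount of product at the outlet or at the end, in percent of the starting material put in, noon
4. amount of product at the outlet or at the end, in percent of the starting material put in, autumn
5. amount of product at the outlet or at the end, in percent of the starting material put in, midnight

You can do the books by hand for dawn. Each mole of starting material needs two of coupling partner to become product, and the charge holds twice as much coupling partner as starting material, so the charge is exactly stoichiometric and neither reagent is in excess at the start. You count in starting material, since the questions are put in percent of it.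

1. **Still unreacted.** Suppose c(coupling partner) stays at two times c(starting material). Then the reciprocal of c(starting material) grows by 2 × 0.00136 M⁻¹ min⁻¹ per unit time. After 25 h that leaves 0.141 M, or 42.6% of the charge. Leaks spare coupling partner, so this entry errs high.

2. **Held as intermediate A.** Set its making equal to its using. That gives 0.0213 M, or 6.46%.

3. **The fork.** Intermediate A couples at 0.00600 M⁻¹ min⁻¹ times c(coupling partner), and it leaks forward at 6.56 × 10⁻⁴ min⁻¹ to intermediate C and 1.79 × 10⁻⁴ min⁻¹ to intermediate B. The two routes are equal at 0.139 M. Call this the crossing concentration c×, the coupling partner level at which coupling matches both forward leaks together. The share going to product, a selectivity, is c/(c + c×).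

4. **The share for this run.** The mean of the first and last c(coupling partner) is 0.471 M, so the share is 77.2%.

5. **Closing the books.** The remaining 50.9% has passed the fork. That makes 39.3% product and 11.6% leaked.

My hand stops at dawn, with 39.3%. The forecast is higher for dawn, at 41%, and it names dawn as best, with noon 33%, autumn 34% and midnight 29%. It counts on “the leaks to intermediates B, C and D taking only a modest share of intermediate A”.

The simulation gives dawn as best: dawn 40.8%, noon 33.1%, autumn 33.7%, midnight 28.8%.

In dawn at 25.0 h, c(coupling partner) reads 0.325 M, above 0.139 M, and c/(c + c×) at the mean level gives 78.0%, while product makes up 77.1% of product and intermediates B, C and D together. The same flask as dawn read at 60.0 h holds 0.203 M of coupling partner, still above c×, where the rule gives 75.6% and the reading is 74.3%.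

Its constants belong to no real substance.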